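**Plan**
- Retrosynthesis first removes the two phenol silyl ethers and the (Z)-enal (aldehyde from the allylic alcohol, alkene from the alkyne, alkyne from the aryl bromide at C5), then cuts the C–O bond of the 4-hydroxybenzoate.
- The core is then cut at C3–C3a. The enabling feature is that C3 of the dihydrofuran carries both the ring A carbon C3a and an exocyclic carbon at ester oxidation level (the CH2O carbon). That is the pattern left when ring A of a 2-arylchroman-4-one shifts from the carbonyl carbon C4 to the neighbouring CH2.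
- The flavanone is cut at C2–aryl (conjugate arylation of a chromone) and the chromone at O1–C2 and C2–C3 (enaminone annulation of a bromo-hydroxyacetophenone).
- Forward: the pyranone ring is built first, C2 is set, the pyranone is contracted to the dihydrofuran, and the ester, alkyne, Z-alkene and aldehyde follow.
- Stereochemistry: C2 (S) comes from a chiral pyridine-oxazoline/palladium catalyst, C3 is relayed from C2 in the ring contraction (trans), and the Z-alkene comes from syn semi-hydrogenation.

Key step: step 5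

Assumption: the (S)-pyridine-oxazoline ligand is taken to give (R)-adducts with cyclic enones and chromones, so the (R)-ligand is specified for the (2S)-flavanone; if the first sample proves (2R), the antipodal ligand is used.

**Step 1**
Reactants: 1 1-(2-hydroxy-3-methoxyphenyl)ethanone
Product: 2 1-(5-bromo-2-hydroxy-3-methoxyphenyl)ethanone
Conditions: NBS (1.05 equiv), MeCN, 0 °C to rt
Reagents that add atoms: N-bromosuccinimide, O=C1CCC(=O)N1Br
Why: Electrophilic aromatic bromination, in which the phenol directs to its only free activated position (para, C5), which is also meta to the acetyl group.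

**Step 2**
Reactants: 2 1-(5-bromo-2-hydroxy-3-methoxyphenyl)ethanone
Product: 4 6-bromo-8-methoxy-4H-chromen-4-one, via enaminone 3 (not isolated)
Conditions: Me2NCH(OMe)2, toluene, 100 °C; evaporate; conc. HCl, CH2Cl2, rt
Reagents that add atoms: N,N-dimethylformamide dimethyl acetal, COC(OC)N(C)C
Why: Enaminone annulation to a chromone: the methyl ketone condenses with the formamide acetal, and acid then promotes addition of the phenol oxygen to the β-carbon with loss of dimethylamine to close the pyranone.

**Step 3**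
Reactants: 5 (4-hydroxy-3-methoxyphenyl)boronic acid
Product: 6 (4-acetoxy-3-methoxyphenyl)boronic acid
Conditions: Ac2O, pyridine, CH2Cl2, 0 °C to rt; dilute aqueous HCl work-up
Reagents that add atoms: acetic anhydride, CC(=O)OC(C)=O
Why: Phenol O-acetylation (boron acetates and boroxine revert to the boronic acid on aqueous work-up), done before the C–C bond formation so that a free 4'-hydroxyflavanone, which racemises by ring opening, never appears.

**Step 4**
Reactants: 4 6-bromo-8-methoxy-4H-chromen-4-one; 6 (4-acetoxy-3-methoxyphenyl)boronic acid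
Product: 7 4-[(2S)-6-bromo-8-methoxy-4-oxo-3,4-dihydro-2H-chromen-2-yl]-2-methoxyphenyl acetate
Conditions: Pd(OCOCF3)2 (5 mol%), (R)-4-tert-butyl-2-(pyridin-2-yl)-4,5-dihydrooxazole (6 mol%), NH4PF6 (30 mol%), H2O (5 equiv), ClCH2CH2Cl, 60 °C
Reagents that add atoms: none
Why: Enantioselective conjugate addition of an arylboronic acid to a chromone under cationic divalent palladium catalysis, in which the aryl–Pd species inserts C2=C3 on the face left open by the ligand tert-butyl group to set C2, and the base-free medium spares the aryl acetate, the aryl bromide (no zerovalent palladium is formed) and the configurationally labile flavanone.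

**Step 5**
Reactants: 7 4-[(2S)-6-bromo-8-methoxy-4-oxo-3,4-dihydro-2H-chromen-2-yl]-2-methoxyphenyl acetate
Product: 9 methyl (2S,3S)-2-(4-acetoxy-3-methoxyphenyl)-5-bromo-7-methoxy-2,3-dihydro-1-benzofuran-3-carboxylate, via methyl enol ether 8 (not isolated)
Conditions: PhI(OAc)2 (1.3 equiv), conc. H2SO4 (0.5 equiv), HC(OMe)3, rt; aqueous NaHCO3 work-up
Reagents that add atoms: trimethyl orthoformate, COC(OC)OC
Why: Acid and HC(OMe)3 turn the ketone into methyl enol ether 8, whose C3 attacks the trivalent iodine electrophile anti to the C2 aryl group while methanol adds at C4, leaving an equatorial C3–I bond antiperiplanar to the C4–C4a bond. Ring A then shifts from C4 to C3 through a bridged phenonium ion as iodobenzene leaves, and the resulting dimethoxycarbenium ion gives the methyl ester on aqueous work-up. The closest known reaction type is the oxidative 1,2-aryl rearrangement of flavanones with PhI(OAc)2 or Tl(NO3)3 in trimethyl orthoformate, which gives methyl trans-2-aryl-2,3-dihydrobenzofuran-3-carboxylates. The dihydrofuran is closed by ring contraction, not cyclisation: the new C3–C3a bond (old C3–C4a) forms by a 3-exo-tet ipso attack of ring A on C3, and the spiro three-membered ring opens at the old C4–C4a bond. The new stereocentre C3 is controlled by C2, because displacement with inversion of the anti-placed iodine puts the ester carbon trans to the aryl group; the trans ester is also the thermodynamic epimer, and C2 is not involved. The step needs ring A to migrate in preference to the 2-aryl group (isoflavone path) and to simple proton loss (flavone path), which is secured by the lone pair of O1 ortho to the migrating carbon and by the electron-poor acetoxy-substituted ring B.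

**Step 6**
Reactants: 9 methyl (2S,3S)-2-(4-acetoxy-3-methoxyphenyl)-5-bromo-7-methoxy-2,3-dihydro-1-benzofuran-3-carboxylate
Product: 10 4-[(2S,3R)-5-bromo-3-(hydroxymethyl)-7-methoxy-2,3-dihydro-1-benzofuran-2-yl]-2-methoxyphenol
Conditions: LiBH4 (4 equiv), THF, 0 °C to rt; aqueous NH4Cl
Reagents that add atoms: none
Why: Hydride reduction of the methyl ester to the primary alcohol with concurrent reductive removal of the aryl acetate, leaving the aryl bromide and the cyclic benzylic ether intact; C3 changes descriptor only (S to R) because the substituent priorities change.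

**Step 7**
Reactants: 10 4-[(2S,3R)-5-bromo-3-(hydroxymethyl)-7-methoxy-2,3-dihydro-1-benzofuran-2-yl]-2-methoxyphenol; 11 4-hydroxybenzoic acid
Product: 12 [(2S,3R)-5-bromo-2-(4-hydroxy-3-methoxyphenyl)-7-methoxy-2,3-dihydro-1-benzofuran-3-yl]methyl 4-hydroxybenzoate
Conditions: PPh3, DIAD, THF, 0 °C to rt
Reagents that add atoms: none
Why: Mitsunobu esterification, in which only the carboxylic acid (pKa about 4.5) is acidic enough to protonate the betaine, so the carboxylate displaces the primary alkoxyphosphonium group while both phenols (pKa about 9–10) stay free, as in known Mitsunobu esterifications of unprotected phenolic acids.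

**Step 8**
Reactants: 12 [(2S,3R)-5-bromo-2-(4-hydroxy-3-methoxyphenyl)-7-methoxy-2,3-dihydro-1-benzofuran-3-yl]methyl 4-hydroxybenzoate
Product: 13 [(2S,3R)-5-bromo-2-{4-[(tert-butyldimethylsilyl)oxy]-3-methoxyphenyl}-7-methoxy-2,3-dihydro-1-benzofuran-3-yl]methyl 4-[(tert-butyldimethylsilyl)oxy]benzoate
Conditions: TBSCl (2.5 equiv), imidazole (5 equiv), DMF, rt
Reagents that add atoms: tert-butyldimethylsilyl chloride, CC(C)(C)[Si](C)(C)Cl
Why: Standard silylation of both phenols, so that the cross-coupling and the MnO2 oxidation meet no free phenol; the ester is inert.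

**Step 9**
Reactants: 13 the bis-silyl aryl bromide; 14 prop-2-yn-1-ol
Product: 15 [(2S,3R)-2-{4-[(tert-butyldimethylsilyl)oxy]-3-methoxyphenyl}-5-(3-hydroxyprop-1-yn-1-yl)-7-methoxy-2,3-dihydro-1-benzofuran-3-yl]methyl 4-[(tert-butyldimethylsilyl)oxy]benzoate
Conditions: Pd(PhCN)2Cl2 (3 mol%), [HP(t-Bu)3]BF4 (6 mol%), CuI (2 mol%), i-Pr2NH, 1,4-dioxane (degassed), rt to 45 °C
Reagents that add atoms: none
Why: Sonogashira coupling, in which the bulky electron-rich phosphine lets zerovalent palladium insert into the electron-rich aryl bromide near room temperature and the hindered amine leaves the ester and aryl silyl ethers alone.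

**Step 10**
Reactants: 15 the aryl propargylic alcohol
Product: 16 [(2S,3R)-2-{4-[(tert-butyldimethylsilyl)oxy]-3-methoxyphenyl}-5-[(1Z)-3-hydroxyprop-1-en-1-yl]-7-methoxy-2,3-dihydro-1-benzofuran-3-yl]methyl 4-[(tert-butyldimethylsilyl)oxy]benzoate
Conditions: H2 (1 atm), Pd/CaCO3 poisoned with Pb(OAc)2, quinoline, EtOAc, rt, stopped after one equivalent of H2
Reagents that add atoms: none
Why: Lindlar semi-hydrogenation, in which syn delivery of hydrogen from the poisoned palladium surface gives the Z-alkene without cleaving the benzylic C–O bond or the ester.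

**Step 11**
Reactants: 16 the (Z)-allylic alcohol
Product: 17 [(2S,3R)-2-{4-[(tert-butyldimethylsilyl)oxy]-3-methoxyphenyl}-7-methoxy-5-[(1Z)-3-oxoprop-1-en-1-yl]-2,3-dihydro-1-benzofuran-3-yl]methyl 4-[(tert-butyldimethylsilyl)oxy]benzoate
Conditions: activated MnO2 (15 equiv), CH2Cl2, rt, dark, short contact time
Reagents that add atoms: none
Why: Selective heterogeneous oxidation of the allylic alcohol under neutral aprotic conditions, which should preserve the Z geometry when light and acid are excluded.

**Step 12**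
Reactants: 17 the bis-silyl (Z)-enal
Product: 18 [(2S,3R)-2-(4-hydroxy-3-methoxyphenyl)-7-methoxy-5-[(1Z)-3-oxoprop-1-en-1-yl]-2,3-dihydro-1-benzofuran-3-yl]methyl 4-hydroxybenzoate
Conditions: Bu4NF (2.2 equiv), AcOH (2.5 equiv), THF, 0 °C
Reagents that add atoms: none
Why: Fluoride cleavage of aryl silyl ethers is fast at 0 °C, and the acetic acid buffer keeps phenoxide and fluoride basicity low so that the benzoate ester and the Z-enal should survive.

**Compound list**
1 | 1-(2-hydroxy-3-methoxyphenyl)ethanone | CC(=O)c1cccc(OC)c1O | starting material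
2 | 1-(5-bromo-2-hydroxy-3-methoxyphenyl)ethanone | CC(=O)c1cc(Br)cc(OC)c1O | intermediate
3 | (E)-1-(5-bromo-2-hydroxy-3-methoxyphenyl)-3-(dimethylamino)prop-2-en-1-one | CN(C)/C=C/C(=O)c1cc(Br)cc(OC)c1O | intermediate
4 | 6-bromo-8-methoxy-4H-chromen-4-one | O=c1ccoc2c(OC)cc(Br)cc12 | intermediate
5 | (4-hydroxy-3-methoxyphenyl)boronic acid | COc1cc(B(O)O)ccc1O | starting material
6 | (4-acetoxy-3-methoxyphenyl)boronic acid | COc1cc(B(O)O)ccc1OC(C)=O | intermediate
7 | 4-[(2S)-6-bromo-8-methoxy-4-oxo-3,4-dihydro-2H-chromen-2-yl]-2-methoxyphenyl acetate | COc1cc([C@H]2Oc3c(OC)cc(Br)cc3C(=O)C2)ccc1OC(C)=O | intermediate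
8 | 4-[(2S)-6-bromo-4,8-dimethoxy-2H-chromen-2-yl]-2-methoxyphenyl acetate | COc1cc([C@H]2Oc3c(OC)cc(Br)cc3C(OC)=C2)ccc1OC(C)=O | intermediate
9 | methyl (2S,3S)-2-(4-acetoxy-3-methoxyphenyl)-5-bromo-7-methoxy-2,3-dihydro-1-benzofuran-3-carboxylate (trans) | COc1cc([C@H]2Oc3c(OC)cc(Br)cc3[C@@H]2C(=O)OC)ccc1OC(C)=O | intermediate
10 | 4-[(2S,3R)-5-bromo-3-(hydroxymethyl)-7-methoxy-2,3-dihydro-1-benzofuran-2-yl]-2-methoxyphenol | COc1cc([C@H]2Oc3c(OC)cc(Br)cc3[C@@H]2CO)ccc1O | intermediate
11 | 4-hydroxybenzoic acid | OC(=O)c1ccc(O)cc1 | starting material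
12 | [(2S,3R)-5-bromo-2-(4-hydroxy-3-methoxyphenyl)-7-methoxy-2,3-dihydro-1-benzofuran-3-yl]methyl 4-hydroxybenzoate | COc1cc([C@H]2Oc3c(OC)cc(Br)cc3[C@@H]2COC(=O)c2ccc(O)cc2)ccc1O | intermediate
13 | [(2S,3R)-5-bromo-2-{4-[(tert-butyldimethylsilyl)oxy]-3-methoxyphenyl}-7-methoxy-2,3-dihydro-1-benzofuran-3-yl]methyl 4-[(tert-butyldimethylsilyl)oxy]benzoate | COc1cc([C@H]2Oc3c(OC)cc(Br)cc3[C@@H]2COC(=O)c2ccc(O[Si](C)(C)C(C)(C)C)cc2)ccc1O[Si](C)(C)C(C)(C)C | intermediate
14 | prop-2-yn-1-ol | OCC#C | starting material
15 | [(2S,3R)-2-{4-[(tert-butyldimethylsilyl)oxy]-3-methoxyphenyl}-5-(3-hydroxyprop-1-yn-1-yl)-7-methoxy-2,3-dihydro-1-benzofuran-3-yl]methyl 4-[(tert-butyldimethylsilyl)oxy]benzoate | COc1cc([C@H]2Oc3c(OC)cc(C#CCO)cc3[C@@H]2COC(=O)c2ccc(O[Si](C)(C)C(C)(C)C)cc2)ccc1O[Si](C)(C)C(C)(C)C | intermediate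
16 | [(2S,3R)-2-{4-[(tert-butyldimethylsilyl)oxy]-3-methoxyphenyl}-5-[(1Z)-3-hydroxyprop-1-en-1-yl]-7-methoxy-2,3-dihydro-1-benzofuran-3-yl]methyl 4-[(tert-butyldimethylsilyl)oxy]benzoate | COc1cc([C@H]2Oc3c(OC)cc(/C=C\CO)cc3[C@@H]2COC(=O)c2ccc(O[Si](C)(C)C(C)(C)C)cc2)ccc1O[Si](C)(C)C(C)(C)C | intermediate
17 | [(2S,3R)-2-{4-[(tert-butyldimethylsilyl)oxy]-3-methoxyphenyl}-7-methoxy-5-[(1Z)-3-oxoprop-1-en-1-yl]-2,3-dihydro-1-benzofuran-3-yl]methyl 4-[(tert-butyldimethylsilyl)oxy]benzoate | COc1cc([C@H]2Oc3c(OC)cc(/C=C\C=O)cc3[C@@H]2COC(=O)c2ccc(O[Si](C)(C)C(C)(C)C)cc2)ccc1O[Si](C)(C)C(C)(C)C | intermediate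
18 | [(2S,3R)-2-(4-hydroxy-3-methoxyphenyl)-7-methoxy-5-[(1Z)-3-oxoprop-1-en-1-yl]-2,3-dihydro-1-benzofuran-3-yl]methyl 4-hydroxybenzoate | COc1cc([C@H]2Oc3c(OC)cc(/C=C\C=O)cc3[C@@H]2COC(=O)c2ccc(O)cc2)ccc1O | target

**Step count**
Total: 12 steps. Longest linear sequence: 11 steps (from 1 through steps 1, 2 and 4–12); step 3 is a one-step branch.

**Steps most likely to fail**

Step 5. The shift of ring A may be outrun by proton loss (dehydrogenation to the flavone), by migration of the 2-aryl group, or by acid solvolysis of the acetate, since the bromine meta to the migrating carbon lowers its aptitude. The fallback separates oxidation from rearrangement and uses a stable leaving group. It sets out from 7 and returns at 9.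
- α-Bromination of 7 with CuBr2 in EtOAc/CHCl3 at reflux should give the trans bromoketone 4-[(2R,3R)-3,6-dibromo-8-methoxy-4-oxo-3,4-dihydro-2H-chromen-2-yl]-2-methoxyphenyl acetate F1. The C2 descriptor changes only because bromine raises the rank of C3.
- HC(OMe)3, MeOH and TsOH convert it into the ketal 4-[(2R,3R)-3,6-dibromo-4,4,8-trimethoxy-3,4-dihydro-2H-chromen-2-yl]-2-methoxyphenyl acetate F2.
- Heating F2 with catalytic ZnBr2 in toluene at 100 °C triggers the same C4-to-C3 shift of ring A with bromide as nucleofuge (the 1,2-aryl shift of α-halo ketals). Inversion at C3 again gives the trans ester, and bromide demethylates the dimethoxycarbenium ion to give 9.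

Step 4. Enantiofacial discrimination may be insufficient, turnover may be slow because the electron-rich arylboronic acid protodeboronates, or the sense of induction may be opposite. The fallback replaces asymmetric catalysis by resolution. It sets out from 4 and 6 and returns at 7.
- The arylation is run with the achiral catalyst Pd(OCOCF3)2/2,2'-bipyridine in aqueous ClCH2CH2Cl to give racemic 4-(6-bromo-8-methoxy-4-oxo-3,4-dihydro-2H-chromen-2-yl)-2-methoxyphenyl acetate F3.
- The enantiomers are separated by preparative chromatography on a cellulose tris(3,5-dimethylphenylcarbamate) phase; the (2S) fraction is 7.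

Step 12. Fluoride or phenoxide may cause Z-to-E isomerisation of the donor-substituted enal, or conjugate addition to it, during desilylation. The fallback reverses the order of the last two operations so that the enal never meets fluoride. It sets out from 16 and returns at 18.
- Treatment of 16 with Bu4NF/AcOH in THF at 0 °C gives [(2S,3R)-2-(4-hydroxy-3-methoxyphenyl)-5-[(1Z)-3-hydroxyprop-1-en-1-yl]-7-methoxy-2,3-dihydro-1-benzofuran-3-yl]methyl 4-hydroxybenzoate F4.
- Its allylic alcohol alone is then oxidised with activated MnO2 in EtOAc/CH2Cl2 in the dark to give 18; allylic alcohols are oxidised much faster than phenols on this reagent.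

**Further compounds**
F1 | step 5 | 4-[(2R,3R)-3,6-dibromo-8-methoxy-4-oxo-3,4-dihydro-2H-chromen-2-yl]-2-methoxyphenyl acetate (trans) | COc1cc([C@H]2Oc3c(OC)cc(Br)cc3C(=O)[C@@H]2Br)ccc1OC(C)=O
F2 | step 5 | 4-[(2R,3R)-3,6-dibromo-4,4,8-trimethoxy-3,4-dihydro-2H-chromen-2-yl]-2-methoxyphenyl acetate | COc1cc([C@H]2Oc3c(OC)cc(Br)cc3C(OC)(OC)[C@@H]2Br)ccc1OC(C)=O
F3 | step 4 | racemic 4-(6-bromo-8-methoxy-4-oxo-3,4-dihydro-2H-chromen-2-yl)-2-methoxyphenyl acetate | COc1cc(C2Oc3c(OC)cc(Br)cc3C(=O)C2)ccc1OC(C)=O
F4 | step 12 | [(2S,3R)-2-(4-hydroxy-3-methoxyphenyl)-5-[(1Z)-3-hydroxyprop-1-en-1-yl]-7-methoxy-2,3-dihydro-1-benzofuran-3-yl]methyl 4-hydroxybenzoate | COc1cc([C@H]2Oc3c(OC)cc(/C=C\CO)cc3[C@@H]2COC(=O)c2ccc(O)cc2)ccc1O
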